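**Retrosynthetic overview**

1. The strategy rests on the seven-membered lactone ring O1–C2(=O)–C3=C4–C5–C6–C7. Its carbonyl carbon C2 lies between the ring oxygen O1 and the alkene carbon C3, so C2 can be brought in as CO, with the ring Z geometry held beforehand in a C3–I bond cis to C5 (iodide 17 → lactone 18).
2. Iodide 17 comes from alkyne 12 by a silicon tether on O6: Ru-catalysed trans-hydrosilylation to oxasiline 14, iododesilylation, then silylation of O6 and release of O7.
3. The C4–C5 bond comes from opening the terminal C5–C6 epoxide 7 with the lithium acetylide of enyne 10.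
4. The C6/C7 pair comes from a matched Sharpless epoxidation of the (S)-allylic alcohol 4, made from geranyl acetate by Shi epoxidation (sets C7) and epoxide-to-allylic-alcohol isomerisation.
5. The lactone is the only ring of the target and is closed in the key step; the oxirane and oxasiline rings are transient.

Key step: step 13

Remarks on the chemistry:
- The lactone numbering above (C3 to C7, O1) is used for these atoms in all intermediates; the target is (6R,7S).
- Assumption: an allylic acetate would be alkynylated by the alkynyl-BF3 reagent of step 7, so the acetate is removed in step 5 and restored in step 8.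
- Assumption: the L-fructose-derived enantiomer of the Shi ketone is available (it can be made from L-sorbose).

**Step 1**
Reactants: 1 geranyl acetate
Product: 2 (2E)-5-[(2S)-3,3-dimethyloxiran-2-yl]-3-methylpent-2-en-1-yl acetate
Conditions: ent-Shi ketone (L-fructose-derived, 30 mol%), Oxone, K2CO3, Bu4NHSO4 (cat.), MeCN/DMM/aq. Na2B4O7–EDTA buffer, −5 → 0 °C
Reagents that add atoms: potassium peroxymonosulfate (active salt of Oxone), [K+].[O-]S(=O)(=O)OO
Why: Shi asymmetric epoxidation, in which the chiral dioxirane should attack the electron-rich distal trisubstituted alkene through a spiro transition state and set the (S) centre (future C7), while the alkene next to the acetate is deactivated.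

**Step 2**
Reactants: 2 (2E)-5-[(2S)-3,3-dimethyloxiran-2-yl]-3-methylpent-2-en-1-yl acetate
Product: 4 (2E,6S)-6-hydroxy-3,7-dimethylocta-2,7-dien-1-yl acetate, via allylic TMS ether 3 (not isolated)
Conditions: TMSOTf, DBU, toluene, 0 °C → rt; then 1 M HCl, THF, 0 °C
Reagents that add atoms: none
Why: TMSOTf/DBU epoxide-to-allylic-silyl-ether isomerisation, in which silyl activation breaks the tertiary C–O bond and DBU removes a methyl proton to give the isopropenyl carbinol; the secondary C7–O bond is untouched, so its configuration is kept, and dilute acid removes the TMS group.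

**Step 3**
Reactants: 4 (2E,6S)-6-hydroxy-3,7-dimethylocta-2,7-dien-1-yl acetate
Product: 5 (2E,6S)-6-hydroxy-3-methyl-6-[(2R)-2-methyloxiran-2-yl]hex-2-en-1-yl acetate
Conditions: Ti(OiPr)4 (20 mol%), L-(+)-DIPT (25 mol%), t-BuOOH (decane), 4 Å MS, CH2Cl2, −20 °C
Reagents that add atoms: tert-butyl hydroperoxide, CC(C)(C)OO
Why: Sharpless asymmetric epoxidation in the matched sense: the (S)-carbinol is the fast-reacting enantiomer with L-(+)-tartrate and the titanium-bound hydroxyl should deliver oxygen to the 1,1-disubstituted alkene to give the erythro epoxy alcohol, setting C6 as (R), while the acetate-bearing alkene has no directing hydroxyl and the slow-reacting minor (R)-alcohol should be left behind.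

**Step 4**
Reactants: 5 (2E,6S)-6-hydroxy-3-methyl-6-[(2R)-2-methyloxiran-2-yl]hex-2-en-1-yl acetate
Product: 6 (2E,6S)-3-methyl-6-[(2R)-2-methyloxiran-2-yl]-6-(triethylsilyloxy)hex-2-en-1-yl acetate
Conditions: TESCl, imidazole, DMAP (cat.), CH2Cl2, 0 °C → rt
Reagents that add atoms: chlorotriethylsilane, CC[Si](Cl)(CC)CC
Why: Standard silylation of the secondary C7 hydroxyl, which blocks Payne rearrangement, consumption of acetylide and later iodoetherification.

**Step 5**
Reactants: 6 (2E,6S)-3-methyl-6-[(2R)-2-methyloxiran-2-yl]-6-(triethylsilyloxy)hex-2-en-1-yl acetate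
Product: 7 (2E,6S)-3-methyl-6-[(2R)-2-methyloxiran-2-yl]-6-(triethylsilyloxy)hex-2-en-1-ol
Conditions: K2CO3 (cat.), MeOH, 0 °C
Reagents that add atoms: none
Why: Base-catalysed transesterification should remove the primary acetate, while the epoxide and the hindered secondary TES ether are expected to tolerate catalytic carbonate at 0 °C.

**Step 6**
Reactants: 8 5-bromo-2-methylpent-2-ene; 9 lithium acetylide–ethylenediamine complex
Product: 10 6-methylhept-5-en-1-yne
Conditions: DMSO, 10 °C → rt
Reagents that add atoms: none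
Why: SN2 alkylation of lithium acetylide by a primary bromide in a dipolar aprotic solvent.

**Step 7**
Reactants: 7 (2E,6S)-3-methyl-6-[(2R)-2-methyloxiran-2-yl]-6-(triethylsilyloxy)hex-2-en-1-ol; 10 6-methylhept-5-en-1-yne
Product: 11 (2E,6S,7R)-3,7,14-trimethyl-6-(triethylsilyloxy)pentadeca-2,13-dien-9-yne-1,7-diol
Conditions: 10 (4 equiv), n-BuLi, THF, −78 °C; add 7; then BF3·OEt2, −78 °C; aq. NH4Cl
Reagents that add atoms: none
Why: BF3-promoted alkynylation of an epoxide (Yamaguchi conditions), in which the alkynyl–boron species should attack the unsubstituted C5 terminus of the 2,2-disubstituted oxirane with the C6–O bond retained, so no stereocentre is touched; the first equivalent of acetylide is spent on the free hydroxyl.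

**Step 8**
Reactants: 11 (2E,6S,7R)-3,7,14-trimethyl-6-(triethylsilyloxy)pentadeca-2,13-dien-9-yne-1,7-diol
Product: 12 (2E,6S,7R)-7-hydroxy-3,7,14-trimethyl-6-(triethylsilyloxy)pentadeca-2,13-dien-9-yn-1-yl acetate
Conditions: Ac2O, pyridine, CH2Cl2, 0 °C → rt (no DMAP)
Reagents that add atoms: acetic anhydride, CC(=O)OC(C)=O
Why: Acylation of the primary allylic alcohol; the tertiary C6 hydroxyl should not react with Ac2O/pyridine in the absence of DMAP.

**Step 9**
Reactants: 12 (2E,6S,7R)-7-hydroxy-3,7,14-trimethyl-6-(triethylsilyloxy)pentadeca-2,13-dien-9-yn-1-yl acetate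
Product: 14 (2E,6S)-3-methyl-6-(triethylsilyloxy)-6-[(6R)-2,2,6-trimethyl-3-(4-methylpent-3-en-1-yl)-5,6-dihydro-2H-1,2-oxasilin-6-yl]hex-2-en-1-yl acetate, via dimethylsilyl ether 13 (not isolated)
Conditions: (HMe2Si)2NH, neat, 60 °C, then evaporate; [Cp*Ru(MeCN)3]PF6 (5 mol%), CH2Cl2, 0 °C → rt
Reagents that add atoms: 1,1,3,3-tetramethyldisilazane, C[SiH](C)N[SiH](C)C
Why: O-silylation of the tertiary hydroxyl followed by Ru-catalysed intramolecular trans-hydrosilylation in the 6-endo-dig mode, which should place Si on C3 and H on C4 anti to each other, so the tether fixes both the regiochemistry and the geometry (Si cis to C5).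

**Step 10**
Reactants: 14 the oxasiline of step 9
Product: 15 (2E,6S,7R,9Z)-7-hydroxy-10-iodo-3,7,14-trimethyl-6-(triethylsilyloxy)pentadeca-2,9,13-trien-1-yl acetate
Conditions: NIS, AgF, MeCN, 0 °C, dark; aq. Na2S2O3/NaHCO3
Reagents that add atoms: N-iodosuccinimide, O=C1CCC(=O)N1I
Why: Fluoride-assisted iododesilylation of an alkenyl siloxane, in which ipso attack of iodine on the activated C3–Si bond should proceed with retention to give the (Z)-iodide and free the C6 hydroxyl, while the C7 silyl ether prevents iodoetherification.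

**Step 11**
Reactants: 15 (2E,6S,7R,9Z)-7-hydroxy-10-iodo-3,7,14-trimethyl-6-(triethylsilyloxy)pentadeca-2,9,13-trien-1-yl acetate
Product: 16 (2E,6S,7R,9Z)-10-iodo-3,7,14-trimethyl-6,7-bis(triethylsilyloxy)pentadeca-2,9,13-trien-1-yl acetate
Conditions: TESOTf, 2,6-lutidine, CH2Cl2, −78 → 0 °C
Reagents that add atoms: triethylsilyl trifluoromethanesulfonate, CC[Si](CC)(CC)OS(=O)(=O)C(F)(F)F
Why: Silyl triflate silylation, the standard way to protect a hindered tertiary alcohol.

**Step 12**
Reactants: 16 (2E,6S,7R,9Z)-10-iodo-3,7,14-trimethyl-6,7-bis(triethylsilyloxy)pentadeca-2,9,13-trien-1-yl acetate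
Product: 17 (2E,6S,7R,9Z)-6-hydroxy-10-iodo-3,7,14-trimethyl-7-(triethylsilyloxy)pentadeca-2,9,13-trien-1-yl acetate
Conditions: PPTS (cat.), MeOH/CH2Cl2, 0 °C, monitored
Reagents that add atoms: none
Why: Acid-catalysed methanolysis of silyl ethers is sterically controlled, so the secondary C7 TES ether should be cleaved clearly faster than the tertiary C6 TES ether.

**Step 13**
Reactants: 17 (2E,6S,7R,9Z)-6-hydroxy-10-iodo-3,7,14-trimethyl-7-(triethylsilyloxy)pentadeca-2,9,13-trien-1-yl acetate
Product: 18 the target lactone as its C6 triethylsilyl ether, (6R,7S)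
Conditions: Pd(PPh3)4 (10 mol%), CO (1 atm), i-Pr2NEt, MeCN, 65 °C, 0.005 M (slow addition of 17)
Reagents that add atoms: carbon monoxide, [C-]#[O+]
Why: Pd(0) should add oxidatively to the C3–I bond with retention of the Z geometry, CO then inserts into the alkenyl–Pd bond, and the C7 hydroxyl attacks the acyl-palladium, with amine-assisted loss of HI returning Pd(0). The closest known reaction type is the palladium-catalysed carbonylative lactonisation of (Z)-hydroxyalkenyl halides to butenolides and larger α,β-unsaturated lactones. The seven-membered ring is closed by a 7-exo-trig acyl substitution that forms C2–C3 and C2–O1 and leaves the carbonyl oxygen exocyclic. No stereocentre is formed or touched, since C6 and C7 are spectators and the C7–O bond is not broken. Ring size is secured by the TES ether on the tertiary C6 oxygen (a free C6 hydroxyl would close the six-membered lactone), and ring geometry by the C3–I bond cis to C5, the only arrangement in which the acyl-palladium can reach O7. Chemoselectivity over the allylic acetate relies on the much faster oxidative addition of the alkenyl iodide, and high dilution with an amine base should suppress intermolecular esterification and a 1,2-silyl shift.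

**Step 14**
Reactants: 18 the target lactone as its C6 triethylsilyl ether
Product: 19 CNP0314901.1, the (6R,7S)-lactone
Conditions: HF·pyridine, pyridine, THF, 0 °C
Reagents that add atoms: none
Why: Buffered fluoride desilylation should cleave the tertiary Si–O bond under mildly acidic conditions that leave the acetate and lactone intact and avoid base-induced translactonisation to the six-membered lactone.

**Compound list**

1 | geranyl acetate, (2E)-3,7-dimethylocta-2,6-dien-1-yl acetate | CC(=O)OC/C=C(\C)CCC=C(C)C | starting material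
2 | (2E)-5-[(2S)-3,3-dimethyloxiran-2-yl]-3-methylpent-2-en-1-yl acetate | CC(=O)OC/C=C(\C)CC[C@@H]1OC1(C)C | intermediate
3 | (2E,6S)-3,7-dimethyl-6-(trimethylsilyloxy)octa-2,7-dien-1-yl acetate | CC(=O)OC/C=C(\C)CC[C@H](O[Si](C)(C)C)C(C)=C | intermediate (not isolated)
4 | (2E,6S)-6-hydroxy-3,7-dimethylocta-2,7-dien-1-yl acetate | CC(=O)OC/C=C(\C)CC[C@H](O)C(C)=C | intermediate
5 | (2E,6S)-6-hydroxy-3-methyl-6-[(2R)-2-methyloxiran-2-yl]hex-2-en-1-yl acetate | CC(=O)OC/C=C(\C)CC[C@H](O)[C@@]1(C)CO1 | intermediate
6 | (2E,6S)-3-methyl-6-[(2R)-2-methyloxiran-2-yl]-6-(triethylsilyloxy)hex-2-en-1-yl acetate | CC(=O)OC/C=C(\C)CC[C@H](O[Si](CC)(CC)CC)[C@@]1(C)CO1 | intermediate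
7 | (2E,6S)-3-methyl-6-[(2R)-2-methyloxiran-2-yl]-6-(triethylsilyloxy)hex-2-en-1-ol | OC/C=C(\C)CC[C@H](O[Si](CC)(CC)CC)[C@@]1(C)CO1 | intermediate
8 | 5-bromo-2-methylpent-2-ene | CC(C)=CCCBr | starting material
9 | lithium acetylide–ethylenediamine complex | [Li+].[C-]#C.NCCN | starting material
10 | 6-methylhept-5-en-1-yne | C#CCCC=C(C)C | intermediate
11 | (2E,6S,7R)-3,7,14-trimethyl-6-(triethylsilyloxy)pentadeca-2,13-dien-9-yne-1,7-diol | OC/C=C(\C)CC[C@H](O[Si](CC)(CC)CC)[C@](C)(O)CC#CCCC=C(C)C | intermediate
12 | (2E,6S,7R)-7-hydroxy-3,7,14-trimethyl-6-(triethylsilyloxy)pentadeca-2,13-dien-9-yn-1-yl acetate | CC(=O)OC/C=C(\C)CC[C@H](O[Si](CC)(CC)CC)[C@](C)(O)CC#CCCC=C(C)C | intermediate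
13 | (2E,6S,7R)-7-(dimethylsilyloxy)-3,7,14-trimethyl-6-(triethylsilyloxy)pentadeca-2,13-dien-9-yn-1-yl acetate | CC(=O)OC/C=C(\C)CC[C@H](O[Si](CC)(CC)CC)[C@](C)(O[SiH](C)C)CC#CCCC=C(C)C | intermediate (not isolated)
14 | (2E,6S)-3-methyl-6-(triethylsilyloxy)-6-[(6R)-2,2,6-trimethyl-3-(4-methylpent-3-en-1-yl)-5,6-dihydro-2H-1,2-oxasilin-6-yl]hex-2-en-1-yl acetate | CC(=O)OC/C=C(\C)CC[C@H](O[Si](CC)(CC)CC)[C@@]1(C)CC=C(CCC=C(C)C)[Si](C)(C)O1 | intermediate
15 | (2E,6S,7R,9Z)-7-hydroxy-10-iodo-3,7,14-trimethyl-6-(triethylsilyloxy)pentadeca-2,9,13-trien-1-yl acetate | CC(=O)OC/C=C(\C)CC[C@H](O[Si](CC)(CC)CC)[C@](C)(O)C/C=C(/CCC=C(C)C)I | intermediate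
16 | (2E,6S,7R,9Z)-10-iodo-3,7,14-trimethyl-6,7-bis(triethylsilyloxy)pentadeca-2,9,13-trien-1-yl acetate | CC(=O)OC/C=C(\C)CC[C@H](O[Si](CC)(CC)CC)[C@](C)(O[Si](CC)(CC)CC)C/C=C(/CCC=C(C)C)I | intermediate
17 | (2E,6S,7R,9Z)-6-hydroxy-10-iodo-3,7,14-trimethyl-7-(triethylsilyloxy)pentadeca-2,9,13-trien-1-yl acetate | CC(=O)OC/C=C(\C)CC[C@H](O)[C@](C)(O[Si](CC)(CC)CC)C/C=C(/CCC=C(C)C)I | intermediate
18 | (6R,7S)-lactone with C6–OTES: seven-membered 2-oxo-oxepine ring carrying 3-(4-methylpent-3-enyl), 6-methyl, 6-triethylsilyloxy and 7-[(3E)-5-acetoxy-3-methylpent-3-enyl] | CC(=O)OC/C=C(\C)CC[C@@H]1OC(=O)C(CCC=C(C)C)=CC[C@@]1(C)O[Si](CC)(CC)CC | intermediate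
19 | CNP0314901.1, the (6R,7S)-lactone with free C6 hydroxyl | CC(=O)OC/C=C(\C)CC[C@@H]1OC(=O)C(CCC=C(C)C)=CC[C@@]1(C)O | target

**Step count**

Total: 14 steps. Longest linear sequence: 13 steps (steps 1–5 and 7–14, from geranyl acetate).

**Steps most likely to fail**

1. Step 13 (carbonylative lactonisation). The hindered secondary hydroxyl, flanked by the quaternary silyloxy carbon, may capture the acyl-palladium too slowly, so that intermolecular esterification, reduction of the C–I bond or slow ionisation of the allylic acetate by Pd(0) take over. Fallback: separate the CO insertion from the ring closure. From 17, palladium-catalysed hydroxycarbonylation (Pd(OAc)2, dppf, CO, water, Et3N, DMF, 50 °C) would give the (2Z,5R,6S,9E)-11-acetoxy-6-hydroxy-5,9-dimethyl-2-(4-methylpent-3-en-1-yl)-5-(triethylsilyloxy)undeca-2,9-dienoic acid F1; any lactone formed at this stage is already 18. Shiina lactonisation of this acid (MNBA, DMAP, CH2Cl2, high dilution) comes back to the route at 18.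

2. Step 10 (iododesilylation). Electrophilic iodine may add to the electron-rich trisubstituted alkenes, or fluoride may loosen the C7 silyl ether and open the way to iodoetherification. Fallback: change the silicon group to a trialkylsilane, whose ipso-iodination is faster. From 14, excess methyllithium (THF, −78 → 0 °C) would open the Si–O bond and remove the acetate to give the (Z)-trimethylsilyl alkene diol F2. Acetylation of the primary hydroxyl (Ac2O, pyridine) would give the acetate F3, and iododesilylation of this vinylsilane (NIS, 2,6-lutidine, HFIP, 0 °C) comes back to the route at 15.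

3. Step 12 (selective mono-desilylation). The two triethylsilyl ethers may not be told apart well enough, leading to over-cleavage to the diol or loss of the tertiary ether. Fallback: replace kinetic discrimination by orthogonal acyl protection. From 15, complete removal of the TES group (PPTS, MeOH, rt) would give the iodo diol F4, and chloroacetylation of the secondary hydroxyl ((ClCH2CO)2O, pyridine, 0 °C) the chloroacetate F5. TESOTf/2,6-lutidine would then silylate the tertiary hydroxyl to give the silyl ether F6, and thiourea/NaHCO3 in EtOH removes the chloroacetate in the presence of the acetate, coming back to the route at 17.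

**Further compounds**

F1 | step 13 | (2Z,5R,6S,9E)-11-acetoxy-6-hydroxy-5,9-dimethyl-2-(4-methylpent-3-en-1-yl)-5-(triethylsilyloxy)undeca-2,9-dienoic acid | CC(=O)OC/C=C(\C)CC[C@H](O)[C@](C)(O[Si](CC)(CC)CC)C/C=C(/CCC=C(C)C)C(O)=O
F2 | step 10 | (2E,6S,7R,9Z)-3,7,14-trimethyl-6-(triethylsilyloxy)-10-(trimethylsilyl)pentadeca-2,9,13-triene-1,7-diol | OC/C=C(\C)CC[C@H](O[Si](CC)(CC)CC)[C@](C)(O)C/C=C(/CCC=C(C)C)[Si](C)(C)C
F3 | step 10 | (2E,6S,7R,9Z)-7-hydroxy-3,7,14-trimethyl-6-(triethylsilyloxy)-10-(trimethylsilyl)pentadeca-2,9,13-trien-1-yl acetate | CC(=O)OC/C=C(\C)CC[C@H](O[Si](CC)(CC)CC)[C@](C)(O)C/C=C(/CCC=C(C)C)[Si](C)(C)C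
F4 | step 12 | (2E,6S,7R,9Z)-6,7-dihydroxy-10-iodo-3,7,14-trimethylpentadeca-2,9,13-trien-1-yl acetate | CC(=O)OC/C=C(\C)CC[C@H](O)[C@](C)(O)C/C=C(/CCC=C(C)C)I
F5 | step 12 | (2E,6S,7R,9Z)-6-(chloroacetoxy)-7-hydroxy-10-iodo-3,7,14-trimethylpentadeca-2,9,13-trien-1-yl acetate | CC(=O)OC/C=C(\C)CC[C@H](OC(=O)CCl)[C@](C)(O)C/C=C(/CCC=C(C)C)I
F6 | step 12 | (2E,6S,7R,9Z)-6-(chloroacetoxy)-10-iodo-3,7,14-trimethyl-7-(triethylsilyloxy)pentadeca-2,9,13-trien-1-yl acetate | CC(=O)OC/C=C(\C)CC[C@H](OC(=O)CCl)[C@](C)(O[Si](CC)(CC)CC)C/C=C(/CCC=C(C)C)I
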